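**Retrosynthetic overview**

1. Rings are lettered A to H from the 2,4,6-trihydroxyphenyl end; in ring A the first ether oxygen sits on carbon 4, and in rings B to H carbon 1 is the one bonded to the oxygen from the preceding ring, the next ether oxygen sitting on carbon 5 of ring B, on carbon 6 of rings C, E and G, and on carbon 4 of rings D and F.
2. Feature: ring D is a phloroglucinol (oxygens on its carbons 1, 3 and 5) whose carbon 4, between the hydroxyl-bearing carbons 3 and 5, carries the oxygen to carbon 1 of ring E, i.e. a folded triketide with an aryloxy group on its central carbon. Ring F repeats this with ring G, and rings C, E and G share one 1,6-diaryloxy-3,4,5-trioxygenated pattern.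
3. Key disconnection: the bond between carbons 1 and 6 of ring D, by Claisen cyclisation of diketo diester 8 built on the oxygen of 2-iodo-3,4,5-trimethoxyphenol (ring E, or ring G). The derived two-ring iodide 14 is made once and used twice, as rings D and E and as rings F and G.
4. The other ethers come from Ullmann couplings of a hindered halide with an unhindered phenol: 14 + 1 (ring H), 14 + 16, then bromide 27 (rings A to C, from three bought arenes) + phenol 18. Global O-demethylation of 28 ends the route.
5. Ring order: rings A, B, C, E, G and H are bought as arenes; only the D-type ring is built (step 5), and its batch is split between ring D and ring F.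

Key step: step 5

Remark: compounds 1, 3, 7, 19, 22 and 25 are taken as purchasable. Diketo diester 8 is drawn as the tetracarbonyl tautomer although it should exist largely as enols. The chain is assembled by γ-acylation of an aryloxyacetoacetate because activated aryloxymalonic acids tend to decarboxylate or close to pyranones. All copper couplings and all handling of free polyphenols are under argon.

**Route**

Step 1
Reactants: 1 3,4,5-trimethoxyphenol
Product: 2 2-iodo-3,4,5-trimethoxyphenol
Conditions: NIS (1.0 equiv), MeCN, −20 to 0 °C, dark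
Reagents that add atoms: N-iodosuccinimide, O=C1CCC(=O)N1I
Why: Electrophilic aromatic iodination of a strongly activated phenol whose only free ring positions (2 and 6, equivalent) lie ortho to the hydroxyl, so one equivalent of NIS at low temperature should give the mono-iodide.

Step 2
Reactants: 2 2-iodo-3,4,5-trimethoxyphenol; 3 methyl 4-chloro-3-oxobutanoate
Product: 4 methyl 4-(2-iodo-3,4,5-trimethoxyphenoxy)-3-oxobutanoate
Conditions: NaH (2.1 equiv), THF–DMF, 0 °C to rt; aq. HCl work-up
Reagents that add atoms: none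
Why: Williamson ether synthesis in which the sodium phenoxide displaces chloride from 3 held as its sodium enolate, the standard entry to 4-aryloxyacetoacetates; the enolate form suppresses self-condensation of 3.

Step 3
Reactants: 4 methyl 4-(2-iodo-3,4,5-trimethoxyphenoxy)-3-oxobutanoate
Product: 6 4-(2-iodo-3,4,5-trimethoxyphenoxy)-1-methoxy-1,3-bis(trimethylsilyloxy)buta-1,3-diene, via mono-silyl enol ether 5 (not isolated)
Conditions: TMSOTf (2.2 equiv), Et3N (2.6 equiv), Et2O, 0 °C to rt; salt layer removed, crude diene used at once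
Reagents that add atoms: trimethylsilyl trifluoromethanesulfonate, C[Si](C)(C)OS(=O)(=O)C(F)(F)F
Why: Double O-silylation of a β-keto ester with TMSOTf and Et3N (first at the ketone enol, then by γ-deprotonation at the aryloxy-bearing methylene) is the established one-flask route to 1,3-bis(silyloxy)buta-1,3-dienes, the neutral equivalents of acetoacetate dianions.

Step 4
Reactants: 6 4-(2-iodo-3,4,5-trimethoxyphenoxy)-1-methoxy-1,3-bis(trimethylsilyloxy)buta-1,3-diene; 7 methyl 3-chloro-3-oxopropanoate (methyl malonyl chloride)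
Product: 8 dimethyl 4-(2-iodo-3,4,5-trimethoxyphenoxy)-3,5-dioxoheptanedioate
Conditions: 7 (1.2 equiv), CH2Cl2, −78 to 20 °C; then 1 M HCl; used without prolonged storage
Reagents that add atoms: none
Why: Acid chlorides acylate 1,3-bis(silyl enol ethers) at the terminal carbon without base (the known route to 3,5-dioxopimelates), so the malonyl unit is placed on the aryloxy-bearing carbon and the acidic methylene of 7 cannot quench the nucleophile.

Step 5
Reactants: 8 dimethyl 4-(2-iodo-3,4,5-trimethoxyphenoxy)-3,5-dioxoheptanedioate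
Product: 9 methyl 2,4,6-trihydroxy-3-(2-iodo-3,4,5-trimethoxyphenoxy)benzoate
Conditions: NaOMe (4 equiv), MeOH, 0 °C to reflux, argon; then cold 1 M HCl to pH 2
Reagents that add atoms: none
Why: Methoxide deprotonates chain carbon 4 first (a diketonate that also shields the 1,3-diketone from retro-Claisen attack) and then chain carbon 6, and the carbanion at carbon 6 adds to the ester carbonyl at chain carbon 1; loss of methoxide and enolisation of the resulting cyclohexanetrione give the phloroglucinol carboxylate as its phenoxide. The closest known reaction is the intramolecular Claisen (Dieckmann-type) condensation by which 3,5-dioxo diesters and the malonate-derived chains of the classical phloroglucinol synthesis are folded to phloroglucinol carboxylates. Ring D closes by a 6-(enolendo)-exo-trig acyl substitution that forms the bond between its carbons 1 and 6, chain carbons 1 to 6 becoming carbons 1 to 6 of ring D, with chain carbon 4 already bonded to the oxygen on carbon 1 of ring E and chain carbon 7 remaining as the ester on carbon 6 of the new ring. No stereocentre is created. The step needs carbon rather than oxygen acylation: lactonisation to a 4-hydroxypyran-2-one is reversible in methanolic methoxide, whereas aromatisation followed by phenoxide formation is not, so the equilibria should drain to 9. The chain is symmetric about its carbon 4, so both termini give the same product, and the aryl iodide and methyl ethers of ring E are inert to methoxide.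

Step 6
Reactants: 9 methyl 2,4,6-trihydroxy-3-(2-iodo-3,4,5-trimethoxyphenoxy)benzoate
Product: 11 2-(2-iodo-3,4,5-trimethoxyphenoxy)benzene-1,3,5-triol, via carboxylic acid 10 (not isolated)
Conditions: 2 M NaOH aq. (degassed), reflux; then HCl to pH 3, 80 °C, argon
Reagents that add atoms: none
Why: Saponification gives the 2,4,6-trihydroxybenzoic acid, which as a vinylogous β-keto acid loses carbon dioxide on warming in dilute acid (the classical decarboxylation of phloroglucinol carboxylic acids).

Step 7
Reactants: 11 2-(2-iodo-3,4,5-trimethoxyphenoxy)benzene-1,3,5-triol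
Product: 12 5-[(tert-butyldiphenylsilyl)oxy]-2-(2-iodo-3,4,5-trimethoxyphenoxy)benzene-1,3-diol
Conditions: TBDPSCl (1.05 equiv), imidazole (2.2 equiv), DMF, −20 to 0 °C
Reagents that add atoms: tert-butyl(chloro)diphenylsilane, CC(C)(C)[Si](Cl)(c1ccccc1)c1ccccc1
Why: Silylation of phenols with the bulky TBDPSCl is governed by sterics, and the hydroxyl on carbon 1 of ring D has two ortho hydrogens whereas the hydroxyls on carbons 3 and 5 are each flanked by the twisted 2-iodoaryloxy group, so mono-silylation should occur at the hydroxyl on carbon 1.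

Step 8
Reactants: 12 5-[(tert-butyldiphenylsilyl)oxy]-2-(2-iodo-3,4,5-trimethoxyphenoxy)benzene-1,3-diol
Product: 13 tert-butyl[4-(2-iodo-3,4,5-trimethoxyphenoxy)-3,5-dimethoxyphenoxy]diphenylsilane
Conditions: MeOH (5 equiv), PPh3 (2.6 equiv), DIAD (2.6 equiv), THF, 0 °C to rt
Reagents that add atoms: methanol, CO
Why: Mitsunobu O-methylation of phenols runs under neutral conditions, so both remaining hydroxyls (on carbons 3 and 5 of ring D) should be methylated without cleavage or migration of the aryl silyl ether.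

Step 9
Reactants: 13 tert-butyl[4-(2-iodo-3,4,5-trimethoxyphenoxy)-3,5-dimethoxyphenoxy]diphenylsilane
Product: 14 5-(benzyloxy)-2-(2-iodo-3,4,5-trimethoxyphenoxy)-1,3-dimethoxybenzene
Conditions: CsF (2 equiv), BnBr (1.5 equiv), DMF, rt
Reagents that add atoms: benzyl bromide, BrCc1ccccc1
Why: Fluoride cleaves the aryl silyl ether to a caesium phenoxide that is benzylated in the same flask (Williamson), exchanging the silyl group for a benzyl ether that survives basic copper couplings.

Step 10
Reactants: 14 5-(benzyloxy)-2-(2-iodo-3,4,5-trimethoxyphenoxy)-1,3-dimethoxybenzene; 1 3,4,5-trimethoxyphenol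
Product: 15 5-(benzyloxy)-1,3-dimethoxy-2-[3,4,5-trimethoxy-2-(3,4,5-trimethoxyphenoxy)phenoxy]benzene
Conditions: 1 (1.5 equiv), CuI (10 mol %), picolinic acid (20 mol %), K3PO4 (2 equiv), DMSO, 90 °C, argon
Reagents that add atoms: none
Why: Ullmann-type diaryl ether synthesis with the CuI/picolinic acid system, which tolerates ortho-disubstituted aryl iodides; the nucleophile is an unhindered phenol and the phloroglucinol-ring oxygen of 14 is masked as a benzyl ether, so 14 cannot couple with itself (here 14 serves as rings F and G, and the new ether joins carbon 6 of ring G to carbon 1 of ring H).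

Step 11
Reactants: 15 5-(benzyloxy)-1,3-dimethoxy-2-[3,4,5-trimethoxy-2-(3,4,5-trimethoxyphenoxy)phenoxy]benzene
Product: 16 3,5-dimethoxy-4-[3,4,5-trimethoxy-2-(3,4,5-trimethoxyphenoxy)phenoxy]phenol
Conditions: hydrogen (1 atm), 10 % Pd/C (palladium on carbon), EtOAc–MeOH, rt
Reagents that add atoms: none
Why: Hydrogenolysis of the benzyl aryl ether leaves diaryl and methyl ethers untouched and frees the unhindered hydroxyl on carbon 1 of ring F.

Step 12
Reactants: 14 5-(benzyloxy)-2-(2-iodo-3,4,5-trimethoxyphenoxy)-1,3-dimethoxybenzene; 16 3,5-dimethoxy-4-[3,4,5-trimethoxy-2-(3,4,5-trimethoxyphenoxy)phenoxy]phenol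
Product: 17 5-(benzyloxy)-2-{2-[3,5-dimethoxy-4-(3,4,5-trimethoxy-2-(3,4,5-trimethoxyphenoxy)phenoxy)phenoxy]-3,4,5-trimethoxyphenoxy}-1,3-dimethoxybenzene (benzyl ether of rings D to H)
Conditions: 14 (1.1 equiv), CuI (20 mol %), picolinic acid (40 mol %), K3PO4 (2 equiv), DMSO, 95 °C, argon
Reagents that add atoms: none
Why: The same Ullmann ether coupling, now joining carbon 6 of ring E in a second portion of 14 to the unhindered phenol oxygen on carbon 1 of ring F in 16.

Step 13
Reactants: 17 benzyl ether of rings D to H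
Product: 18 4-{2-[3,5-dimethoxy-4-(3,4,5-trimethoxy-2-(3,4,5-trimethoxyphenoxy)phenoxy)phenoxy]-3,4,5-trimethoxyphenoxy}-3,5-dimethoxyphenol (rings D to H with the hydroxyl on carbon 1 of ring D free)
Conditions: hydrogen (1 atm), 10 % Pd/C (palladium on carbon), EtOAc–MeOH, rt
Reagents that add atoms: none
Why: Hydrogenolysis of the benzyl ether frees the hydroxyl on carbon 1 of ring D without touching the other ethers.

Step 14
Reactants: 19 3-(benzyloxy)-4,5-dimethoxybenzaldehyde
Product: 21 3-(benzyloxy)-4,5-dimethoxyphenol, via aryl formate 20 (not isolated)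
Conditions: mCPBA (1.3 equiv), CH2Cl2, rt; aq. NaHCO3 wash; then K2CO3 (0.2 equiv), MeOH, rt
Reagents that add atoms: 3-chloroperoxybenzoic acid, OOC(=O)c1cccc(Cl)c1
Why: Baeyer–Villiger (Dakin-type) oxidation of an electron-rich benzaldehyde proceeds with aryl migration to the aryl formate, which methanolysis cleaves to the phenol whose oxygen becomes the ether oxygen between rings A and B.

Step 15
Reactants: 21 3-(benzyloxy)-4,5-dimethoxyphenol; 22 2-iodo-1,3,5-trimethoxybenzene
Product: 23 1-(benzyloxy)-2,3-dimethoxy-5-(2,4,6-trimethoxyphenoxy)benzene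
Conditions: 22 (1.2 equiv), CuI (10 mol %), picolinic acid (20 mol %), K3PO4 (2 equiv), DMSO, 90 °C, argon
Reagents that add atoms: none
Why: Ullmann ether coupling of the unhindered ring B phenol with the di-ortho-methoxy iodide forms the ether between carbon 4 of ring A and carbon 1 of ring B.

Step 16
Reactants: 23 1-(benzyloxy)-2,3-dimethoxy-5-(2,4,6-trimethoxyphenoxy)benzene
Product: 24 2,3-dimethoxy-5-(2,4,6-trimethoxyphenoxy)phenol
Conditions: hydrogen (1 atm), 10 % Pd/C (palladium on carbon), EtOAc–MeOH, rt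
Reagents that add atoms: none
Why: Hydrogenolysis of the benzyl ether frees the hydroxyl on carbon 5 of ring B.

Step 17
Reactants: 25 5-iodo-1,2,3-trimethoxybenzene
Product: 26 2-bromo-1-iodo-3,4,5-trimethoxybenzene
Conditions: NBS (1.05 equiv), MeCN, rt, dark
Reagents that add atoms: N-bromosuccinimide, O=C1CCC(=O)N1Br
Why: Electrophilic bromination; ring positions 4 and 6 of 25 are equivalent and each is ortho and para to methoxy groups, so monobromination should give the 1,2-dihalide with iodine next to the ring hydrogen.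

Step 18
Reactants: 24 2,3-dimethoxy-5-(2,4,6-trimethoxyphenoxy)phenol; 26 2-bromo-1-iodo-3,4,5-trimethoxybenzene
Product: 27 2-[3-(2-bromo-3,4,5-trimethoxyphenoxy)-4,5-dimethoxyphenoxy]-1,3,5-trimethoxybenzene (rings A to C with bromine on carbon 6 of ring C)
Conditions: 26 (1.2 equiv), CuI (10 mol %), picolinic acid (20 mol %), K3PO4 (2 equiv), DMSO, 80 °C, argon
Reagents that add atoms: none
Why: Ullmann ether coupling chemoselective for the C–I bond over the more hindered C–Br bond (aryl iodides react below the temperature aryl bromides need), forming the ether from carbon 5 of ring B to carbon 1 of ring C and keeping the bromine on carbon 6 of ring C for the fragment union.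

Step 19
Reactants: 18 phenol of rings D to H; 27 bromide of rings A to C
Product: 28 henicosa-O-methyl ether of the target (all 21 hydroxyls as OMe)
Conditions: 27 (1.2 equiv), CuI (30 mol %), 2,2,6,6-tetramethylheptane-3,5-dione (60 mol %), Cs2CO3 (2 equiv), NMP, 120 °C, argon
Reagents that add atoms: none
Why: Ullmann ether coupling of an aryl bromide with the CuI/diketone ligand system at raised temperature; the phenol partner is unhindered (carbons 2 and 6 of ring D are CH), which offsets the two ortho substituents of the bromide in forming the ether from carbon 6 of ring C to carbon 1 of ring D.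

Step 20
Reactants: 28 henicosa-O-methyl ether
Product: 29 CNP0175816.0 (target octamer)
Conditions: BBr3 (45 equiv), CH2Cl2, −78 °C to rt; then MeOH and water at 0 °C; gel filtration (MeOH), argon
Reagents that add atoms: none
Why: BBr3 cleaves aryl methyl ethers by Lewis acid–base complexation and bromide attack at methyl while diaryl ether bonds are inert, so all 21 methyl ethers should be removed and hydrolysis of the borates should give the free polyphenol.

**Compound list**

1 | 3,4,5-trimethoxyphenol | COc1cc(O)cc(OC)c1OC | starting material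
2 | 2-iodo-3,4,5-trimethoxyphenol | COc1cc(O)c(I)c(OC)c1OC | intermediate
3 | methyl 4-chloro-3-oxobutanoate | COC(=O)CC(=O)CCl | starting material
4 | methyl 4-(2-iodo-3,4,5-trimethoxyphenoxy)-3-oxobutanoate | COC(=O)CC(=O)COc1cc(OC)c(OC)c(OC)c1I | intermediate
5 | methyl 4-(2-iodo-3,4,5-trimethoxyphenoxy)-3-(trimethylsilyloxy)but-2-enoate (alkene geometry immaterial) | COC(=O)C=C(COc1cc(OC)c(OC)c(OC)c1I)O[Si](C)(C)C | intermediate (not isolated)
6 | 4-(2-iodo-3,4,5-trimethoxyphenoxy)-1-methoxy-1,3-bis(trimethylsilyloxy)buta-1,3-diene (alkene geometry immaterial) | COC(O[Si](C)(C)C)=CC(O[Si](C)(C)C)=COc1cc(OC)c(OC)c(OC)c1I | intermediate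
7 | methyl 3-chloro-3-oxopropanoate | COC(=O)CC(Cl)=O | starting material
8 | dimethyl 4-(2-iodo-3,4,5-trimethoxyphenoxy)-3,5-dioxoheptanedioate | COC(=O)CC(=O)C(Oc1cc(OC)c(OC)c(OC)c1I)C(=O)CC(=O)OC | intermediate
9 | methyl 2,4,6-trihydroxy-3-(2-iodo-3,4,5-trimethoxyphenoxy)benzoate | COC(=O)c1c(O)cc(O)c(Oc2cc(OC)c(OC)c(OC)c2I)c1O | intermediate
10 | 2,4,6-trihydroxy-3-(2-iodo-3,4,5-trimethoxyphenoxy)benzoic acid | OC(=O)c1c(O)cc(O)c(Oc2cc(OC)c(OC)c(OC)c2I)c1O | intermediate (not isolated)
11 | 2-(2-iodo-3,4,5-trimethoxyphenoxy)benzene-1,3,5-triol | Oc1cc(O)c(Oc2cc(OC)c(OC)c(OC)c2I)c(O)c1 | intermediate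
12 | 5-[(tert-butyldiphenylsilyl)oxy]-2-(2-iodo-3,4,5-trimethoxyphenoxy)benzene-1,3-diol | CC(C)(C)[Si](Oc1cc(O)c(Oc2cc(OC)c(OC)c(OC)c2I)c(O)c1)(c1ccccc1)c1ccccc1 | intermediate
13 | tert-butyl[4-(2-iodo-3,4,5-trimethoxyphenoxy)-3,5-dimethoxyphenoxy]diphenylsilane | CC(C)(C)[Si](Oc1cc(OC)c(Oc2cc(OC)c(OC)c(OC)c2I)c(OC)c1)(c1ccccc1)c1ccccc1 | intermediate
14 | 5-(benzyloxy)-2-(2-iodo-3,4,5-trimethoxyphenoxy)-1,3-dimethoxybenzene | COc1cc(OCc2ccccc2)cc(OC)c1Oc1cc(OC)c(OC)c(OC)c1I | intermediate
15 | 5-(benzyloxy)-1,3-dimethoxy-2-[3,4,5-trimethoxy-2-(3,4,5-trimethoxyphenoxy)phenoxy]benzene | COc1cc(OCc2ccccc2)cc(OC)c1Oc1cc(OC)c(OC)c(OC)c1Oc1cc(OC)c(OC)c(OC)c1 | intermediate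
16 | 3,5-dimethoxy-4-[3,4,5-trimethoxy-2-(3,4,5-trimethoxyphenoxy)phenoxy]phenol | COc1cc(O)cc(OC)c1Oc1cc(OC)c(OC)c(OC)c1Oc1cc(OC)c(OC)c(OC)c1 | intermediate
17 | 5-(benzyloxy)-2-{2-[3,5-dimethoxy-4-(3,4,5-trimethoxy-2-(3,4,5-trimethoxyphenoxy)phenoxy)phenoxy]-3,4,5-trimethoxyphenoxy}-1,3-dimethoxybenzene | COc1cc(OCc2ccccc2)cc(OC)c1Oc1cc(OC)c(OC)c(OC)c1Oc1cc(OC)c(Oc2cc(OC)c(OC)c(OC)c2Oc2cc(OC)c(OC)c(OC)c2)c(OC)c1 | intermediate
18 | 4-{2-[3,5-dimethoxy-4-(3,4,5-trimethoxy-2-(3,4,5-trimethoxyphenoxy)phenoxy)phenoxy]-3,4,5-trimethoxyphenoxy}-3,5-dimethoxyphenol | COc1cc(O)cc(OC)c1Oc1cc(OC)c(OC)c(OC)c1Oc1cc(OC)c(Oc2cc(OC)c(OC)c(OC)c2Oc2cc(OC)c(OC)c(OC)c2)c(OC)c1 | intermediate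
19 | 3-(benzyloxy)-4,5-dimethoxybenzaldehyde | COc1cc(C=O)cc(OCc2ccccc2)c1OC | starting material
20 | 3-(benzyloxy)-4,5-dimethoxyphenyl formate | COc1cc(OC=O)cc(OCc2ccccc2)c1OC | intermediate (not isolated)
21 | 3-(benzyloxy)-4,5-dimethoxyphenol | COc1cc(O)cc(OCc2ccccc2)c1OC | intermediate
22 | 2-iodo-1,3,5-trimethoxybenzene | COc1cc(OC)c(I)c(OC)c1 | starting material
23 | 1-(benzyloxy)-2,3-dimethoxy-5-(2,4,6-trimethoxyphenoxy)benzene | COc1cc(OC)c(Oc2cc(OC)c(OC)c(OCc3ccccc3)c2)c(OC)c1 | intermediate
24 | 2,3-dimethoxy-5-(2,4,6-trimethoxyphenoxy)phenol | COc1cc(OC)c(Oc2cc(O)c(OC)c(OC)c2)c(OC)c1 | intermediate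
25 | 5-iodo-1,2,3-trimethoxybenzene | COc1cc(I)cc(OC)c1OC | starting material
26 | 2-bromo-1-iodo-3,4,5-trimethoxybenzene | COc1cc(I)c(Br)c(OC)c1OC | intermediate
27 | 2-[3-(2-bromo-3,4,5-trimethoxyphenoxy)-4,5-dimethoxyphenoxy]-1,3,5-trimethoxybenzene | COc1cc(OC)c(Oc2cc(OC)c(OC)c(Oc3cc(OC)c(OC)c(OC)c3Br)c2)c(OC)c1 | intermediate
28 | henicosa-O-methyl ether of the target | COc1cc(OC)c(Oc2cc(OC)c(OC)c(Oc3cc(OC)c(OC)c(OC)c3Oc3cc(OC)c(Oc4cc(OC)c(OC)c(OC)c4Oc4cc(OC)c(Oc5cc(OC)c(OC)c(OC)c5Oc5cc(OC)c(OC)c(OC)c5)c(OC)c4)c(OC)c3)c2)c(OC)c1 | intermediate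
29 | CNP0175816.0 | Oc1cc(O)c(Oc2cc(O)c(O)c(Oc3cc(O)c(O)c(O)c3Oc3cc(O)c(Oc4cc(O)c(O)c(O)c4Oc4cc(O)c(Oc5cc(O)c(O)c(O)c5Oc5cc(O)c(O)c(O)c5)c(O)c4)c(O)c3)c2)c(O)c1 | target

**Step count**

Total: 20 steps. Longest linear sequence: 15 steps (steps 1 to 13, then 19 and 20).

**Steps most likely to fail**

Step 5 (key step). The diketone enolate may acylate on oxygen and stay as the pyranone lactone, or methoxide may split the 1,3-diketone by retro-Claisen scission before ring closure. The fallback abandons the ring construction and makes the hindered ether between carbon 4 of ring D and carbon 1 of ring E by a copper coupling. It sets out from 26. Bought 2,6-dimethoxybenzene-1,4-diol is benzylated at its unhindered hydroxyl (BnBr, K2CO3, acetone) to give 4-(benzyloxy)-2,6-dimethoxyphenol F1. Coupling of F1 with 26 at the C–I bond (CuI, picolinic acid, K3PO4, DMSO, 90 °C) should give 5-(benzyloxy)-2-(2-bromo-3,4,5-trimethoxyphenoxy)-1,3-dimethoxybenzene F2. Bromine–lithium exchange (n-BuLi, THF, −78 °C) and quenching with iodine converts F2 into 14, where the route is rejoined.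

Step 7. Silylation may not discriminate well between the hydroxyl on carbon 1 of ring D and the two statistically favoured hydroxyls on carbons 3 and 5, or may run on to bis-silylation. The fallback keeps the ester of 9 as a chelation handle and sets out from 9. TMSCHN2 (MeOH–toluene, 0 °C) should methylate only the unchelated hydroxyl para to the ester, giving methyl 2,6-dihydroxy-3-(2-iodo-3,4,5-trimethoxyphenoxy)-4-methoxybenzoate F3. BnBr and K2CO3 in acetone should then benzylate the less hindered of the two chelated hydroxyls, the one with a ring hydrogen beside it, giving methyl 6-(benzyloxy)-2-hydroxy-3-(2-iodo-3,4,5-trimethoxyphenoxy)-4-methoxybenzoate F4. MeI and K2CO3 in DMF at 60 °C methylate the last hydroxyl, giving methyl 6-(benzyloxy)-3-(2-iodo-3,4,5-trimethoxyphenoxy)-2,4-dimethoxybenzoate F5. KOH in DMSO–water at 100 °C gives 6-(benzyloxy)-3-(2-iodo-3,4,5-trimethoxyphenoxy)-2,4-dimethoxybenzoic acid F6, and protodecarboxylation (catalytic Ag2CO3, AcOH, DMSO, 120 °C) returns the route to 14.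

Step 19. Oxidative addition of the di-ortho-substituted, electron-rich bromide may be too slow at this late stage, so that protodebromination or simple recovery of both fragments wins. The fallback changes the electrophile and sets out from 27. Bromine–lithium exchange (n-BuLi, THF, −78 °C) followed by iodine should give 2-[3-(2-iodo-3,4,5-trimethoxyphenoxy)-4,5-dimethoxyphenoxy]-1,3,5-trimethoxybenzene F7. F7 is coupled with 18 under the milder iodide conditions of step 12 (CuI, picolinic acid, K3PO4, DMSO, 95 °C), coming back to the route at 28.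

**Further compounds**

F1 | step 5 | 4-(benzyloxy)-2,6-dimethoxyphenol | COc1cc(OCc2ccccc2)cc(OC)c1O
F2 | step 5 | 5-(benzyloxy)-2-(2-bromo-3,4,5-trimethoxyphenoxy)-1,3-dimethoxybenzene | COc1cc(OCc2ccccc2)cc(OC)c1Oc1cc(OC)c(OC)c(OC)c1Br
F3 | step 7 | methyl 2,6-dihydroxy-3-(2-iodo-3,4,5-trimethoxyphenoxy)-4-methoxybenzoate | COC(=O)c1c(O)cc(OC)c(Oc2cc(OC)c(OC)c(OC)c2I)c1O
F4 | step 7 | methyl 6-(benzyloxy)-2-hydroxy-3-(2-iodo-3,4,5-trimethoxyphenoxy)-4-methoxybenzoate | COC(=O)c1c(OCc2ccccc2)cc(OC)c(Oc2cc(OC)c(OC)c(OC)c2I)c1O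
F5 | step 7 | methyl 6-(benzyloxy)-3-(2-iodo-3,4,5-trimethoxyphenoxy)-2,4-dimethoxybenzoate | COC(=O)c1c(OCc2ccccc2)cc(OC)c(Oc2cc(OC)c(OC)c(OC)c2I)c1OC
F6 | step 7 | 6-(benzyloxy)-3-(2-iodo-3,4,5-trimethoxyphenoxy)-2,4-dimethoxybenzoic acid | OC(=O)c1c(OCc2ccccc2)cc(OC)c(Oc2cc(OC)c(OC)c(OC)c2I)c1OC
F7 | step 19 | 2-[3-(2-iodo-3,4,5-trimethoxyphenoxy)-4,5-dimethoxyphenoxy]-1,3,5-trimethoxybenzene | COc1cc(OC)c(Oc2cc(OC)c(OC)c(Oc3cc(OC)c(OC)c(OC)c3I)c2)c(OC)c1
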